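**Plan**
- The target is a trimer of 8-methoxynaphthalen-1-ol (units A, B, C). The retrosynthesis cuts the C2(A)–C2(B) biaryl bond first and the C4(B)–C2(C) biaryl bond second, so all three units come from one monomer.
- Enabling feature: C2 of ring A and C2 of ring B each lie ortho to a phenolic oxygen on C1, and both peri carbons C8 carry OMe. One Si(t-Bu)2 atom bridging O1(A) and O1(B) therefore holds C2–Br of A next to C2–H of B and next to no other C–H.
- Forward: the MOM ether of the monomer is lithiated and brominated at C2. This one bromide gives the boronate (unit C) by Miyaura borylation and the bromonaphthol (unit A) by MOM removal. Para-bromination of the monomer gives unit B, and a Suzuki–Miyaura coupling joins C to B, leaving only O1(B) free.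
- Sequential silylation builds the O1(A)–Si–O1(B) bridge, intramolecular Pd-catalysed C–H arylation closes a seven-membered dioxasilepine ring and forms the A–B bond, and fluoride then acid remove bridge and MOM.
- Stereochemistry: there is no stereocentre and neither biaryl axis is configurationally stable, so nothing has to be set.

Key step: step 8

Assumption: 8-methoxynaphthalen-1-ol is taken as a catalogue compound (otherwise it is one monomethylation from naphthalene-1,8-diol).

**Route**

Step 1
Reactants: 1 8-methoxynaphthalen-1-ol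
Product: 2 1-methoxy-8-(methoxymethoxy)naphthalene
Conditions: NaH, DMF, 0 °C; then MOMCl, 0 °C to rt
Reagents that add atoms: chloromethyl methyl ether (MOMCl), COCCl
Why: NaH breaks the peri O–H···OMe hydrogen bond and the sodium naphthoxide is O-alkylated by the reactive α-chloro ether (Williamson-type MOM protection).

Step 2
Reactants: 2 1-methoxy-8-(methoxymethoxy)naphthalene
Product: 4 2-bromo-8-methoxy-1-(methoxymethoxy)naphthalene, via aryllithium 3 (not isolated)
Conditions: n-BuLi, TMEDA, Et2O, 0 °C to rt; then BrCCl2CCl2Br, −78 °C to rt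
Reagents that add atoms: 1,2-dibromo-1,1,2,2-tetrachloroethane, ClC(Cl)(Br)C(Cl)(Cl)Br
Why: Directed ortho-metalation, in which the MOM acetal oxygens chelate lithium and direct deprotonation to C2 (OMOM outranks OMe as a director, so C7 should stay untouched), followed by electrophilic bromination of the aryllithium by bromine transfer from the vicinal dibromide (which collapses to tetrachloroethene and LiBr), places bromine at C2 only.

Step 3
Reactants: 4 2-bromo-8-methoxy-1-(methoxymethoxy)naphthalene
Product: 5 2-[8-methoxy-1-(methoxymethoxy)naphthalen-2-yl]-4,4,5,5-tetramethyl-1,3,2-dioxaborolane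
Conditions: B2pin2, PdCl2(dppf) (3 mol %), KOAc, 1,4-dioxane, 90 °C, argon
Reagents that add atoms: bis(pinacolato)diboron (B2pin2), CC1(C)OB(OC1(C)C)B1OC(C)(C)C(C)(C)O1
Why: Miyaura borylation: zerovalent palladium inserts into the C2–Br bond, acetate-assisted transmetalation with the diboron and reductive elimination give the aryl pinacol boronate, and the weak base leaves the MOM acetal and the methyl ether untouched and disfavours biaryl homocoupling.

Step 4
Reactants: 4 2-bromo-8-methoxy-1-(methoxymethoxy)naphthalene
Product: 6 2-bromo-8-methoxynaphthalen-1-ol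
Conditions: HCl (cat.), MeOH, 50 °C
Reagents that add atoms: none
Why: Acid-catalysed acetal methanolysis removes the aryl MOM group while the aryl bromide and the methyl ether are inert (MOM deprotection).

Step 5
Reactants: 1 8-methoxynaphthalen-1-ol
Product: 7 4-bromo-8-methoxynaphthalen-1-ol
Conditions: NBS (1.0 equiv), MeCN, −20 to 0 °C
Reagents that add atoms: N-bromosuccinimide (NBS), O=C1CCC(=O)N1Br
Why: Electrophilic aromatic bromination of a 1-naphthol in MeCN goes para to the hydroxyl (C4), and the free-phenol ring is far more activated than the methoxy-bearing ring.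

Step 6
Reactants: 5 2-[8-methoxy-1-(methoxymethoxy)naphthalen-2-yl]-4,4,5,5-tetramethyl-1,3,2-dioxaborolane; 7 4-bromo-8-methoxynaphthalen-1-ol
Product: 8 8-methoxy-4-[8-methoxy-1-(methoxymethoxy)naphthalen-2-yl]naphthalen-1-ol
Conditions: Pd(OAc)2 (3 mol %), SPhos (6 mol %), K3PO4, toluene/H2O 10:1, 80 °C
Reagents that add atoms: none
Why: Suzuki–Miyaura cross-coupling forms the C4(B)–C2(C) bond; the electron-rich dialkylbiarylphosphine lets zerovalent palladium insert into the electron-rich, peri-flanked bromide even as its phenoxide, and the MOM group survives the base.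

Step 7
Reactants: 6 2-bromo-8-methoxynaphthalen-1-ol; 8 8-methoxy-4-[8-methoxy-1-(methoxymethoxy)naphthalen-2-yl]naphthalen-1-ol
Product: 10 di-tert-butyl[(2-bromo-8-methoxynaphthalen-1-yl)oxy]({8-methoxy-4-[8-methoxy-1-(methoxymethoxy)naphthalen-2-yl]naphthalen-1-yl}oxy)silane, via aryloxysilyl triflate 9 (not isolated)
Conditions: t-Bu2Si(OTf)2 (1.0 equiv), Et3N, CH2Cl2, −78 to 0 °C (slow addition of 6); then 8, Et3N, DMAP (cat.), rt to 40 °C
Reagents that add atoms: di-tert-butylsilyl bis(trifluoromethanesulfonate), CC(C)(C)[Si](OS(=O)(=O)C(F)(F)F)(OS(=O)(=O)C(F)(F)F)C(C)(C)C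
Why: Sequential nucleophilic substitution at silicon (temporary silicon tether): the first triflate is displaced by 6 at low temperature, the second is much less reactive and is displaced only when 8 is added and warmed, and 8 offers only O1 of ring B because O1 of ring C is MOM-capped; 6 goes first so that the MOM group never meets the more Lewis-acidic bis-triflate.

Step 8
Reactants: 10 di-tert-butyl[(2-bromo-8-methoxynaphthalen-1-yl)oxy]({8-methoxy-4-[8-methoxy-1-(methoxymethoxy)naphthalen-2-yl]naphthalen-1-yl}oxy)silane
Product: 11 di-tert-butylsilylene-bridged trimer (2,2'-binaphthyl whose O1 and O1' are joined by Si(t-Bu)2 in a seven-membered dinaphtho[1,2-d:2',1'-f][1,3,2]dioxasilepine ring; OMe at C8 and C8'; 8-methoxy-1-(methoxymethoxy)naphthalen-2-yl at C4' of ring B)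
Conditions: Pd(OAc)2 (5 mol %), PCy3·HBF4 (10 mol %), CsO2CCMe3 (2 equiv), p-xylene, 130 °C, argon
Reagents that add atoms: none
Why: Zerovalent palladium (formed from Pd(OAc)2 and PCy3) inserts into the C2–Br bond of ring A, pivalate then assists concerted metalation–deprotonation of the C2–H bond of ring B, and C–C reductive elimination from the resulting eight-membered diaryl palladacycle forms the C2(A)–C2(B) bond. The closest known reaction type is the palladium-catalysed intramolecular C–H arylation of bis(aryloxy)di-tert-butylsilanes built from a 2-bromophenol and a phenol, which gives unsymmetrical 2,2'-biphenols and binaphthols after desilylation. The one ring closed is the seven-membered 1,3-dioxa-2-silepine ring (C2(A), C1(A), O, Si, O, C1(B), C2(B)), and it is closed by aryl–aryl reductive elimination, that is, by intramolecular direct arylation. No stereocentre is created and the new axis rotates freely once the bridge is removed, so no stereocontrol is needed. The step needs cross-coupling over homo-coupling and attack at C2 of ring B, not at C3 or on ring C; the O–Si–O bridge secures both, because C2–H of ring B is the only C–H ortho to the bridging oxygen (the peri carbon C8 bears OMe), C3 could be reached only through a strained meta-bridged ring, and ring C is held away by the C4(B) link. The two tert-butyl groups shield silicon from pivalate, and the non-polar solvent keeps the Si–O bonds, the MOM acetal and the methyl ethers intact.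

Step 9
Reactants: 11 di-tert-butylsilylene-bridged trimer
Product: 13 8,8',8''-trimethoxy-[2,2':4',2''-ternaphthalene]-1,1',1''-triol, via MOM-protected trimer 12 (not isolated)
Conditions: TBAF (Bu4NF), THF, 0 °C to rt, argon; then conc. HCl, MeOH, 50 °C
Reagents that add atoms: none
Why: Fluoride attacks silicon and releases both naphthol oxygens from the silylene (desilylation driven by the Si–F bond), and the acidified methanol then cleaves the remaining aryl MOM acetal while the three methyl ethers stay in place (one-pot global deprotection under argon to protect the electron-rich binaphthol from air).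

**Compound list**
1 | 8-methoxynaphthalen-1-ol | COc1cccc2cccc(O)c12 | starting material
2 | 1-methoxy-8-(methoxymethoxy)naphthalene | COCOc1cccc2cccc(OC)c12 | intermediate
3 | [8-methoxy-1-(methoxymethoxy)naphthalen-2-yl]lithium | [Li]c1ccc2cccc(OC)c2c1OCOC | intermediate
4 | 2-bromo-8-methoxy-1-(methoxymethoxy)naphthalene | COCOc1c(Br)ccc2cccc(OC)c12 | intermediate
5 | 2-[8-methoxy-1-(methoxymethoxy)naphthalen-2-yl]-4,4,5,5-tetramethyl-1,3,2-dioxaborolane | COCOc1c(B2OC(C)(C)C(C)(C)O2)ccc2cccc(OC)c12 | intermediate
6 | 2-bromo-8-methoxynaphthalen-1-ol | COc1cccc2ccc(Br)c(O)c12 | intermediate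
7 | 4-bromo-8-methoxynaphthalen-1-ol | COc1cccc2c(Br)ccc(O)c12 | intermediate
8 | 8-methoxy-4-[8-methoxy-1-(methoxymethoxy)naphthalen-2-yl]naphthalen-1-ol | COc1cccc2c(-c3ccc4cccc(OC)c4c3OCOC)ccc(O)c12 | intermediate
9 | [(2-bromo-8-methoxynaphthalen-1-yl)oxy]di-tert-butylsilyl trifluoromethanesulfonate | COc1cccc2ccc(Br)c(O[Si](OS(=O)(=O)C(F)(F)F)(C(C)(C)C)C(C)(C)C)c12 | intermediate
10 | di-tert-butyl[(2-bromo-8-methoxynaphthalen-1-yl)oxy]({8-methoxy-4-[8-methoxy-1-(methoxymethoxy)naphthalen-2-yl]naphthalen-1-yl}oxy)silane | COc1cccc2ccc(Br)c(O[Si](C(C)(C)C)(C(C)(C)C)Oc3ccc(-c4ccc5cccc(OC)c5c4OCOC)c4cccc(OC)c34)c12 | intermediate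
11 | di-tert-butylsilylene-bridged trimer (dinaphtho[1,2-d:2',1'-f][1,3,2]dioxasilepine core; OMe at C8 and C8'; 8-methoxy-1-(methoxymethoxy)naphthalen-2-yl at C4' of ring B) | COc1cccc2ccc3-c4cc(-c5ccc6cccc(OC)c6c5OCOC)c5cccc(OC)c5c4O[Si](C(C)(C)C)(C(C)(C)C)Oc3c12 | intermediate
12 | 8,8',8''-trimethoxy-1''-(methoxymethoxy)-[2,2':4',2''-ternaphthalene]-1,1'-diol | COc1cccc2ccc(-c3cc(-c4ccc5cccc(OC)c5c4OCOC)c4cccc(OC)c4c3O)c(O)c12 | intermediate
13 | 8,8',8''-trimethoxy-[2,2':4',2''-ternaphthalene]-1,1',1''-triol | COc1cccc2ccc(-c3cc(-c4ccc5cccc(OC)c5c4O)c4cccc(OC)c4c3O)c(O)c12 | target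

**Step count**
Total steps: 9. Longest linear sequence: 7 steps (steps 1, 2, 3, 6, 7, 8, 9).

**Steps most likely to fail**

1. Step 8. The crowded seven-membered closure may be slow, so that the palladated ring A is protonated instead (hydrodebromination), or pivalate may open the Si–O bridge before the C–H bond is reached. The fallback gives up the tether and joins the rings by an intermolecular cross-coupling. It sets out from 8: ortho-bromination of the free naphthol (NBS, i-Pr2NH cat., CH2Cl2, 0 °C; C4 is blocked, so only C2 of ring B is open) should give 2-bromo-8-methoxy-4-[8-methoxy-1-(methoxymethoxy)naphthalen-2-yl]naphthalen-1-ol F1. Suzuki–Miyaura coupling of F1 with boronate 5 (Pd(OAc)2, SPhos, K3PO4, toluene/H2O, 80 °C) should give 8,8',8''-trimethoxy-1,1''-bis(methoxymethoxy)-[2,2':4',2''-ternaphthalen]-1'-ol F2. Methanolic HCl at 50 °C then removes both MOM groups, and the fallback comes back to the route at 13.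

2. Step 7. The two substitutions at silicon may not stay sequential (scrambling to symmetrical bis(aryloxy)silanes), the second substitution may stall at the crowded silicon, or the silyl triflate may strip the MOM group. The fallback replaces the bis-electrophile by a hydrosilane whose Si–H is activated only after the first naphthol is in place. It sets out from 6: silylation with t-Bu2SiHCl (imidazole, DMF, rt to 50 °C) should give [(2-bromo-8-methoxynaphthalen-1-yl)oxy]di-tert-butylsilane F3. Si–H bromination with NBS (CH2Cl2, 0 °C) should give bromo[(2-bromo-8-methoxynaphthalen-1-yl)oxy]di-tert-butylsilane F4. F4 is treated directly with the sodium naphthoxide of 8 (NaH, THF/DMF, rt to 50 °C), and the fallback comes back at 10.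

3. Step 6. Protodeboronation of the ortho-alkoxy boronate 5 may outrun the slow oxidative addition into the electron-rich naphthoxide bromide. The fallback reverses the polarity of the coupling. It sets out from 7: silylation (TIPSCl, imidazole, DMF) should give [(4-bromo-8-methoxynaphthalen-1-yl)oxy]tri(propan-2-yl)silane F5. Miyaura borylation (B2pin2, PdCl2(dppf), KOAc, dioxane, 90 °C) should give {[8-methoxy-4-(4,4,5,5-tetramethyl-1,3,2-dioxaborolan-2-yl)naphthalen-1-yl]oxy}tri(propan-2-yl)silane F6. Suzuki–Miyaura coupling of F6 with bromide 4 (Pd(OAc)2, SPhos, K3PO4, toluene/H2O, 80 °C) should give ({8-methoxy-4-[8-methoxy-1-(methoxymethoxy)naphthalen-2-yl]naphthalen-1-yl}oxy)tri(propan-2-yl)silane F7. TBAF (Bu4NF) in THF then removes the silyl group, and the fallback comes back at 8.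

**Further compounds**
F1 | step 8 | 2-bromo-8-methoxy-4-[8-methoxy-1-(methoxymethoxy)naphthalen-2-yl]naphthalen-1-ol | Oc1c(Br)cc(-c2ccc3cccc(OC)c3c2OCOC)c2cccc(OC)c12
F2 | step 8 | 8,8',8''-trimethoxy-1,1''-bis(methoxymethoxy)-[2,2':4',2''-ternaphthalen]-1'-ol | COCOc1c(-c2cc(-c3ccc4cccc(OC)c4c3OCOC)c3cccc(OC)c3c2O)ccc2cccc(OC)c12
F3 | step 7 | [(2-bromo-8-methoxynaphthalen-1-yl)oxy]di-tert-butylsilane | COc1cccc2ccc(Br)c(O[SiH](C(C)(C)C)C(C)(C)C)c12
F4 | step 7 | bromo[(2-bromo-8-methoxynaphthalen-1-yl)oxy]di-tert-butylsilane | COc1cccc2ccc(Br)c(O[Si](Br)(C(C)(C)C)C(C)(C)C)c12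
F5 | step 6 | [(4-bromo-8-methoxynaphthalen-1-yl)oxy]tri(propan-2-yl)silane | COc1cccc2c(Br)ccc(O[Si](C(C)C)(C(C)C)C(C)C)c12
F6 | step 6 | {[8-methoxy-4-(4,4,5,5-tetramethyl-1,3,2-dioxaborolan-2-yl)naphthalen-1-yl]oxy}tri(propan-2-yl)silane | COc1cccc2c(B3OC(C)(C)C(C)(C)O3)ccc(O[Si](C(C)C)(C(C)C)C(C)C)c12
F7 | step 6 | ({8-methoxy-4-[8-methoxy-1-(methoxymethoxy)naphthalen-2-yl]naphthalen-1-yl}oxy)tri(propan-2-yl)silane | COc1cccc2c(-c3ccc4cccc(OC)c4c3OCOC)ccc(O[Si](C(C)C)(C(C)C)C(C)C)c12
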